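**Direct plan and its weak points**

A direct plan would condense acetophenone A2 with the benzyl-protected aldehyde A1 (Claisen–Schmidt) to chalcone A3, close ring C oxidatively, debenzylate, and free the 5-OH of the 5-methyl ether A4 last.
Its weakest part would be the build-up of A1 from 2,6-dimethoxyphenol: two bromination/lithiation–formylation cycles, a Dakin oxidation and a methylation, only to place one carbon and one oxygen on ring B.
The oxidative ring closure of A3 with iodine in hot DMSO would be the second: an electron-rich chalcone can be iodinated on the ring, lose its benzyl group to HI, or stop at the flavanone.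
The last step would be the worst to run on precious material: BCl3 must cleave one of six methyl ethers beside a free 3'-OH, and boron bound to the 3'-oxygen can take a flanking methyl group as well.

**Plan of the new route**

The retrosynthesis cuts ring A, not ring C: the C5–C4a bond (6π-electrocyclisation of a ketene) and the C8–C8a bond (cross-coupling), leading back to a 2-aryl-4-pyranone and a dimethyl squarate unit.
The pyranone is cut at O1–C6 and C3–C4 to an aryl methyl ketone and a three-carbon acid chloride; the 3'-oxygen comes from lithiation between two methoxy groups.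
Ring order: ring B is bought, ring C (the 4-pyranone) is made second, ring A is built last; the flavone nucleus first appears in the key step.
Feature used: ring A is the tetrad C5(OH)–C6(OMe)–C7(OMe)–C8(H) fused to the enol ether bond C8a=C4a of ring C, which is a 2,3-dimethoxycyclobutenone (C=O, two C–OMe, one CH) on C6 of a 4-pyranone.
The ketone carbon becomes the free, chelated 5-OH, so no methyl ether is cleaved; no B-ring aldehyde and no chalcone cyclisation occur.

Key step: step 7

Remark: the target is achiral; C4 of 11, 13 and 14 and C4a of 16 are racemic stereocentres that vanish on aromatisation. In the fallback text Ar stands for 2,4,5-trimethoxy-3-[tri(propan-2-yl)silyloxy]phenyl.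

**Route**

Step 1
Reactants: 1 1-(2,4,5-trimethoxyphenyl)ethan-1-one
Product: 2 2-methyl-2-(2,4,5-trimethoxyphenyl)-1,3-dioxolane
Conditions: (TMSOCH2)2, TMSOTf (5 mol %), CH2Cl2, −78 to −20 °C; pyridine quench
Reagents that add atoms: 1,2-bis(trimethylsilyloxy)ethane C[Si](C)(C)OCCO[Si](C)(C)C
Why: Ketalisation by silyl transfer masks the ketone against butyllithium, and a ketone ketal, unlike an aldehyde acetal, has no acidic hydrogen on the acetal carbon.

Step 2
Reactants: 2 2-methyl-2-(2,4,5-trimethoxyphenyl)-1,3-dioxolane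
Product: 6 1-(3-hydroxy-2,4,5-trimethoxyphenyl)ethan-1-one, via aryllithium 3 (not isolated), via arylboronate 4 (not isolated), via ketal phenol 5 (not isolated)
Conditions: n-BuLi, THF, 0 °C; B(OMe)3, −78 °C to rt; 30% H2O2, aq. NaOH, 0 °C; Na2S2O3; then 2 M HCl, THF, rt
Reagents that add atoms: hydrogen peroxide OO; water O
Why: Directed ortho metalation should remove H3, which lies between two methoxy groups and is the most acidic ring hydrogen (the quaternary ketal carbon is only a weak director), and borylation, peroxide oxidation (aryl shift from boron to oxygen) and acid hydrolysis of the ketal give the phenol ketone.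

Step 3
Reactants: 6 1-(3-hydroxy-2,4,5-trimethoxyphenyl)ethan-1-one
Product: 7 1-{2,4,5-trimethoxy-3-[tri(propan-2-yl)silyloxy]phenyl}ethan-1-one
Conditions: i-Pr3SiCl, imidazole, DMF, 40 °C
Reagents that add atoms: chlorotri(propan-2-yl)silane CC(C)[Si](Cl)(C(C)C)C(C)C
Why: Silylation of the only hydroxyl (substitution at silicon) installs a bulky group that should survive enolisation, acid, zinc amide, palladium and 110 °C and is removed by fluoride alone.

Step 4
Reactants: 7 1-{2,4,5-trimethoxy-3-[tri(propan-2-yl)silyloxy]phenyl}ethan-1-one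
Product: 9 2-{2,4,5-trimethoxy-3-[tri(propan-2-yl)silyloxy]phenyl}-4H-pyran-4-one, via ethoxyenedione 8 (not isolated)
Conditions: (E)-3-ethoxyacryloyl chloride, MgBr2·OEt2, i-Pr2NEt, CH2Cl2, 0 to 25 °C; aq. HCl wash; then TsOH·H2O (10 mol %), toluene, 60 °C
Reagents that add atoms: (E)-3-ethoxyacryloyl chloride CCO/C=C/C(Cl)=O
Why: Soft-enolisation C-acylation of the magnesium enolate (crossed Claisen type) gives β-diketone 8, and acid-catalysed 6-endo oxa-Michael addition of the enol oxygen to the β-ethoxy enone with loss of ethanol closes ring C as the 4-pyranone.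

Step 5
Reactants: 10 3,4-dimethoxycyclobut-3-ene-1,2-dione (dimethyl squarate)
Product: 11 4-hydroxy-2,3-dimethoxycyclobut-2-en-1-one (racemic)
Conditions: LiAlH(OtBu)3, THF, −78 °C; cold aq. NH4Cl; used at once
Reagents that add atoms: none
Why: 1,2-Reduction of one of the two equivalent vinylogous ester carbonyl groups by a bulky monohydride should stop at the hydroxycyclobutenone because the aluminium alkoxide is not reduced further; the new stereocentre is racemic and is lost later.

Step 6
Reactants: 9 2-{2,4,5-trimethoxy-3-[tri(propan-2-yl)silyloxy]phenyl}-4H-pyran-4-one; 11 4-hydroxy-2,3-dimethoxycyclobut-2-en-1-one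
Product: 14 2,3-dimethoxy-4-(4-oxo-6-{2,4,5-trimethoxy-3-[tri(propan-2-yl)silyloxy]phenyl}-4H-pyran-2-yl)cyclobut-2-en-1-one (racemic), via pyranonylzinc chloride 12 (not isolated), via chlorocyclobutenone 13 (not isolated)
Conditions: 9: TMPZnCl·LiCl (TMP = 2,2,6,6-tetramethylpiperidin-1-yl), MgCl2, THF, −20 to 25 °C; 11: 1-chloro-N,N,2-trimethylprop-1-en-1-amine, CH2Cl2, −20 °C; solutions combined, Pd2(dba)3 (2.5 mol %), tri(2-furyl)phosphine (10 mol %), −20 to 25 °C
Reagents that add atoms: none
Why: Proposed new method: zincation of 9 should occur at C6, the ring hydrogen next to the ring oxygen and β to the magnesium-complexed carbonyl (C3 is shielded by the aryl group), the neutral α-chloroenamine converts allylic alcohol 11 into chloride 13, oxidative addition of zerovalent palladium into the allylic α-keto C–Cl bond gives an η3-oxocyclobutenyl palladium chloride, and transmetalation with 12 and reductive elimination at the CH terminus (the other terminus is a methoxy-bearing carbon where coupling would break the vinylogous ester) give 14 in a Negishi-type coupling; the closest known reaction type is the palladium-catalysed cross-coupling of 4-chlorocyclobut-2-enones with aryl- and heteroarylstannanes, and the new stereocentre C4 is racemic.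

Step 7
Reactants: 14 2,3-dimethoxy-4-(4-oxo-6-{2,4,5-trimethoxy-3-[tri(propan-2-yl)silyloxy]phenyl}-4H-pyran-2-yl)cyclobut-2-en-1-one
Product: 17 5-hydroxy-6,7-dimethoxy-2-{2,4,5-trimethoxy-3-[tri(propan-2-yl)silyloxy]phenyl}-4H-chromen-4-one, via dienylketene 15 (not isolated), via cyclohexadienone 16 (not isolated)
Conditions: toluene (0.02 M), 110 °C, argon
Reagents that add atoms: none
Why: Thermal conrotatory 4π ring opening of the C1–C4 bond of the cyclobutenone gives dienylketene 15, whose ketene carbon closes onto C5 of the pyranone in a 6π disrotatory electrocyclisation to dienone 16, and enolisation gives aromatic ring A. The closest known reaction type is the thermal rearrangement of 4-aryl- and 4-heteroarylcyclobut-2-enones to fused phenols, the closing stage of a Danheiser benzannulation. Ring A closes in the pericyclic 6π mode by forming the C5–C4a bond, the C8–C8a bond being already in place, and ring C is untouched. No stereocentre remains, since racemic C4 of 14 and C4a of 16 both become sp2. The step needs the pyranonyl group to rotate inward on ring opening; ring opening is reversible while cyclisation and enolisation are not, and the hydrogen/heteroaryl pair has no strong outward bias, so the material should funnel to the phenol. The oxygen pattern is fixed by construction: the ketone carbon becomes C5 (free OH, hydrogen-bonded to C4=O), the two methoxy-bearing carbons become C6 and C7, and the CH becomes C8.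

Step 8
Reactants: 17 5-hydroxy-6,7-dimethoxy-2-{2,4,5-trimethoxy-3-[tri(propan-2-yl)silyloxy]phenyl}-4H-chromen-4-one
Product: 18 psiadiarabicin (5-hydroxy-2-(3-hydroxy-2,4,5-trimethoxyphenyl)-6,7-dimethoxy-4H-chromen-4-one)
Conditions: Bu4NF, AcOH, THF, 0 °C
Reagents that add atoms: none
Why: Fluoride-induced cleavage of the aryl silyl ether under acetic acid buffering should touch neither the methyl ethers nor the pyranone, so both phenols of the target appear without any ether cleavage.

**Compound list**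

1 | 1-(2,4,5-trimethoxyphenyl)ethan-1-one | CC(=O)c1cc(OC)c(OC)cc1OC | starting material
2 | 2-methyl-2-(2,4,5-trimethoxyphenyl)-1,3-dioxolane | CC1(OCCO1)c1cc(OC)c(OC)cc1OC | intermediate
3 | [2,3,6-trimethoxy-5-(2-methyl-1,3-dioxolan-2-yl)phenyl]lithium | COc1cc(C2(C)OCCO2)c(OC)c([Li])c1OC | intermediate
4 | dimethyl [2,3,6-trimethoxy-5-(2-methyl-1,3-dioxolan-2-yl)phenyl]boronate | COB(OC)c1c(OC)c(C2(C)OCCO2)cc(OC)c1OC | intermediate
5 | 2,3,6-trimethoxy-5-(2-methyl-1,3-dioxolan-2-yl)phenol | COc1cc(C2(C)OCCO2)c(OC)c(O)c1OC | intermediate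
6 | 1-(3-hydroxy-2,4,5-trimethoxyphenyl)ethan-1-one | CC(=O)c1cc(OC)c(OC)c(O)c1OC | intermediate
7 | 1-{2,4,5-trimethoxy-3-[tri(propan-2-yl)silyloxy]phenyl}ethan-1-one | CC(=O)c1cc(OC)c(OC)c(O[Si](C(C)C)(C(C)C)C(C)C)c1OC | intermediate
8 | (E)-5-ethoxy-1-{2,4,5-trimethoxy-3-[tri(propan-2-yl)silyloxy]phenyl}pent-4-ene-1,3-dione | CCO/C=C/C(=O)CC(=O)c1cc(OC)c(OC)c(O[Si](C(C)C)(C(C)C)C(C)C)c1OC | intermediate
9 | 2-{2,4,5-trimethoxy-3-[tri(propan-2-yl)silyloxy]phenyl}-4H-pyran-4-one | O=c1ccoc(-c2cc(OC)c(OC)c(O[Si](C(C)C)(C(C)C)C(C)C)c2OC)c1 | intermediate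
10 | 3,4-dimethoxycyclobut-3-ene-1,2-dione (dimethyl squarate) | COC1=C(OC)C(=O)C1=O | starting material
11 | 4-hydroxy-2,3-dimethoxycyclobut-2-en-1-one (racemic) | COC1=C(OC)C(O)C1=O | intermediate
12 | chloro(4-oxo-6-{2,4,5-trimethoxy-3-[tri(propan-2-yl)silyloxy]phenyl}-4H-pyran-2-yl)zinc | Cl[Zn]c1cc(=O)cc(-c2cc(OC)c(OC)c(O[Si](C(C)C)(C(C)C)C(C)C)c2OC)o1 | intermediate
13 | 4-chloro-2,3-dimethoxycyclobut-2-en-1-one (racemic) | COC1=C(OC)C(Cl)C1=O | intermediate
14 | 2,3-dimethoxy-4-(4-oxo-6-{2,4,5-trimethoxy-3-[tri(propan-2-yl)silyloxy]phenyl}-4H-pyran-2-yl)cyclobut-2-en-1-one (racemic) | COC1=C(OC)C(c2cc(=O)cc(-c3cc(OC)c(OC)c(O[Si](C(C)C)(C(C)C)C(C)C)c3OC)o2)C1=O | intermediate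
15 | (3E)-2,3-dimethoxy-4-(4-oxo-6-{2,4,5-trimethoxy-3-[tri(propan-2-yl)silyloxy]phenyl}-4H-pyran-2-yl)buta-1,3-dien-1-one | O=C=C(OC)\C(OC)=C/c1cc(=O)cc(-c2cc(OC)c(OC)c(O[Si](C(C)C)(C(C)C)C(C)C)c2OC)o1 | intermediate
16 | 6,7-dimethoxy-2-{2,4,5-trimethoxy-3-[tri(propan-2-yl)silyloxy]phenyl}-4aH-chromene-4,5-dione (racemic) | COC1=C(OC)C(=O)C2C(=O)C=C(c3cc(OC)c(OC)c(O[Si](C(C)C)(C(C)C)C(C)C)c3OC)OC2=C1 | intermediate
17 | 5-hydroxy-6,7-dimethoxy-2-{2,4,5-trimethoxy-3-[tri(propan-2-yl)silyloxy]phenyl}-4H-chromen-4-one | COc1cc(-c2cc(=O)c3c(O)c(OC)c(OC)cc3o2)c(OC)c(O[Si](C(C)C)(C(C)C)C(C)C)c1OC | intermediate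
18 | psiadiarabicin, 5-hydroxy-2-(3-hydroxy-2,4,5-trimethoxyphenyl)-6,7-dimethoxy-4H-chromen-4-one (achiral) | COc1cc(-c2cc(=O)c3c(O)c(OC)c(OC)cc3o2)c(OC)c(O)c1OC | target

**Count**

Total steps: 8. Longest linear sequence: 7 (steps 1–4 and 6–8).

**Steps most likely to fail**

1. Step 6 (Proposed new method). What may go wrong: ionisation of chloride 13 with loss of chloromethane before oxidative addition, zincation of 9 at C3 or C5, or reductive elimination at the methoxy-bearing allyl terminus. The fallback uses known chemistry, sets out from 9 and 10 and comes back at 17. Pyranone 9 is magnesiated at C6 (TMPMgCl·LiCl, THF, −40 °C) and added to dimethyl squarate 10 at −78 °C to give the 1,2-adduct 4-hydroxy-2,3-dimethoxy-4-(4-oxo-6-Ar-4H-pyran-2-yl)cyclobut-2-en-1-one F1. Heating (p-xylene, 140 °C) should give, by the usual thermal ring expansion of squarate adducts with the hydroxyl rotating outward, the hydroquinone 5,8-dihydroxy-6,7-dimethoxy-2-Ar-4H-chromen-4-one F2. The non-chelated 8-OH alone is triflated (PhNTf2, K2CO3, acetone) to 5-hydroxy-6,7-dimethoxy-4-oxo-2-Ar-4H-chromen-8-yl trifluoromethanesulfonate F3. Transfer hydrogenolysis of the triflate (Pd(OAc)2, dppf, HCO2H, Et3N, DMF, 80 °C) gives 17.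

2. Step 7. What may go wrong: outward rotation of the pyranonyl group on ring opening, so that the ketene is used up by dimerisation or adventitious nucleophiles instead of cyclising. The fallback sets out from 14 and comes back at 17. Compound 14 is heated in wet 1,4-dioxane (100 °C) so that the ketene is taken up by water as 2,3-dimethoxy-4-(4-oxo-6-Ar-4H-pyran-2-yl)but-3-enoic acid F4. The acid is cyclised under the classical conditions for 4-arylbut-3-enoic acids (Ac2O, NaOAc, 120 °C), where the double-bond geometry equilibrates through the mixed anhydride, to 6,7-dimethoxy-4-oxo-2-Ar-4H-chromen-5-yl acetate F5. Mild methanolysis (NH4OAc, MeOH) returns 17.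

3. Step 2. What may go wrong: lithiation at C6 beside the ketal through coordination to its oxygens, or incomplete borylation of the hindered aryllithium. The fallback sets out from 1 and comes back at 6. Chelation-controlled cleavage of the methoxy group ortho to the acetyl group (AlCl3, CH2Cl2) gives 1-(2-hydroxy-4,5-dimethoxyphenyl)ethan-1-one F6. Bromination (NBS, MeCN) at the only free position ortho to the hydroxyl gives 1-(3-bromo-2-hydroxy-4,5-dimethoxyphenyl)ethan-1-one F7. O-Methylation (MeI, K2CO3, acetone) gives 1-(3-bromo-2,4,5-trimethoxyphenyl)ethan-1-one F8. Miyaura borylation (B2pin2, PdCl2(dppf), KOAc, dioxane, 90 °C) gives 1-[2,4,5-trimethoxy-3-(4,4,5,5-tetramethyl-1,3,2-dioxaborolan-2-yl)phenyl]ethan-1-one F9, and oxidation (NaBO3·4H2O, THF/H2O) gives 6.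

**Further compounds**

F1 | step 6 | 4-hydroxy-2,3-dimethoxy-4-(4-oxo-6-{2,4,5-trimethoxy-3-[tri(propan-2-yl)silyloxy]phenyl}-4H-pyran-2-yl)cyclobut-2-en-1-one (racemic) | COC1=C(OC)C(O)(c2cc(=O)cc(-c3cc(OC)c(OC)c(O[Si](C(C)C)(C(C)C)C(C)C)c3OC)o2)C1=O
F2 | step 6 | 5,8-dihydroxy-6,7-dimethoxy-2-{2,4,5-trimethoxy-3-[tri(propan-2-yl)silyloxy]phenyl}-4H-chromen-4-one | COc1c(OC)c(O)c2c(=O)cc(-c3cc(OC)c(OC)c(O[Si](C(C)C)(C(C)C)C(C)C)c3OC)oc2c1O
F3 | step 6 | 5-hydroxy-6,7-dimethoxy-4-oxo-2-{2,4,5-trimethoxy-3-[tri(propan-2-yl)silyloxy]phenyl}-4H-chromen-8-yl trifluoromethanesulfonate | COc1c(OC)c(O)c2c(=O)cc(-c3cc(OC)c(OC)c(O[Si](C(C)C)(C(C)C)C(C)C)c3OC)oc2c1OS(=O)(=O)C(F)(F)F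
F4 | step 7 | 2,3-dimethoxy-4-(4-oxo-6-{2,4,5-trimethoxy-3-[tri(propan-2-yl)silyloxy]phenyl}-4H-pyran-2-yl)but-3-enoic acid (racemic, E/Z mixture) | OC(=O)C(OC)C(OC)=Cc1cc(=O)cc(-c2cc(OC)c(OC)c(O[Si](C(C)C)(C(C)C)C(C)C)c2OC)o1
F5 | step 7 | 6,7-dimethoxy-4-oxo-2-{2,4,5-trimethoxy-3-[tri(propan-2-yl)silyloxy]phenyl}-4H-chromen-5-yl acetate | COc1cc2oc(-c3cc(OC)c(OC)c(O[Si](C(C)C)(C(C)C)C(C)C)c3OC)cc(=O)c2c(OC(C)=O)c1OC
F6 | step 2 | 1-(2-hydroxy-4,5-dimethoxyphenyl)ethan-1-one | CC(=O)c1cc(OC)c(OC)cc1O
F7 | step 2 | 1-(3-bromo-2-hydroxy-4,5-dimethoxyphenyl)ethan-1-one | CC(=O)c1cc(OC)c(OC)c(Br)c1O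
F8 | step 2 | 1-(3-bromo-2,4,5-trimethoxyphenyl)ethan-1-one | CC(=O)c1cc(OC)c(OC)c(Br)c1OC
F9 | step 2 | 1-[2,4,5-trimethoxy-3-(4,4,5,5-tetramethyl-1,3,2-dioxaborolan-2-yl)phenyl]ethan-1-one | CC(=O)c1cc(OC)c(OC)c(B2OC(C)(C)C(C)(C)O2)c1OC
A1 | direct plan | 3-(benzyloxy)-2,4,5-trimethoxybenzaldehyde | COc1cc(C=O)c(OC)c(OCc2ccccc2)c1OC
A2 | direct plan | 1-(2-hydroxy-4,5,6-trimethoxyphenyl)ethan-1-one | COc1cc(O)c(C(C)=O)c(OC)c1OC
A3 | direct plan | (E)-3-[3-(benzyloxy)-2,4,5-trimethoxyphenyl]-1-(2-hydroxy-4,5,6-trimethoxyphenyl)prop-2-en-1-one | COc1cc(O)c(C(=O)/C=C/c2cc(OC)c(OC)c(OCc3ccccc3)c2OC)c(OC)c1OC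
A4 | direct plan | 2-(3-hydroxy-2,4,5-trimethoxyphenyl)-5,6,7-trimethoxy-4H-chromen-4-one | COc1cc2oc(-c3cc(OC)c(OC)c(O)c3OC)cc(=O)c2c(OC)c1OC
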